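**Strategy.** The target is two identical (3S,4S)-4-(3,4-dimethoxybenzyl)butyrolactones joined through their C3 benzyl groups to one diaryl ether. One enantiopure lactone is therefore made once and alkylated twice with a bis(benzyl bromide). The route rests on the C3–C4 bond of that lactone ring. C4, the ring methine between O–C5H2 and the veratryl CH2, is hidden as the prochiral central CH2 of a 3-arylpropyl diazoacetate whose diazo carbon becomes C3. The chiral carboxamidate Rh2(4S-MPPIM)4 converts this acyclic ester into the lactone by carbene insertion into one enantiotopic C–H bond, closing the five-membered ring and fixing C4 in one operation. C3 is then set trans by enolate alkylation.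

Key step: step 3

Remark on the chemistry: both lactone rings are read as trans-(3S,4S); the 4S antipode of the catalyst (MPPIM = methyl 2-oxo-1-(3-phenylpropanoyl)imidazolidine-4-carboxylate) is assumed to give the (S)-lactone, and the antipodal catalyst would be used without other change if the sense of induction proved opposite.

**Route**

Step 1
Reactants: 1 3-(3,4-dimethoxyphenyl)propan-1-ol; 2 bromoacetyl bromide
Product: 3 3-(3,4-dimethoxyphenyl)propyl 2-bromoacetate
Conditions: NaHCO3, MeCN, 0 °C to rt
Reagents that add atoms: none
Why: O-acylation of a primary alcohol by the acyl bromide (esterification), which is far more electrophilic than the alkyl bromide end; no stereocentre is involved.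

Step 2
Reactants: 3 3-(3,4-dimethoxyphenyl)propyl 2-bromoacetate
Product: 6 3-(3,4-dimethoxyphenyl)propyl 2-diazoacetate, via alkylated ditosylhydrazide 4 (not isolated), via tosyldiazene 5 (not isolated)
Conditions: TsNHNHTs (2 equiv), DBU (5 equiv), THF, 0 °C
Reagents that add atoms: N,N'-ditosylhydrazine Cc1ccc(cc1)S(=O)(=O)NNS(=O)(=O)c1ccc(C)cc1
Why: Diazoacetate synthesis from a bromoacetate and N,N'-ditosylhydrazine: N-alkylation followed by two base-induced eliminations of p-toluenesulfinate should give the diazo ester under conditions that leave the ester intact.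

Step 3
Reactants: 6 3-(3,4-dimethoxyphenyl)propyl 2-diazoacetate
Product: 7 (4S)-4-[(3,4-dimethoxyphenyl)methyl]oxolan-2-one
Conditions: Rh2(4S-MPPIM)4 (1 mol %), CH2Cl2, reflux, 6 added by syringe pump over 10 h
Reagents that add atoms: none
Why: Rh2(4S-MPPIM)4, a divalent rhodium carboxamidate, expels N2 from 6 and the resulting catalyst-bound carbene carbon (the future C3) inserts into one C–H bond of the central CH2 of the propyl chain (the future C4) through a concerted, asynchronous three-centre transition state, so that the C3–C4 bond and the lactone ring form together. The closest known reaction type is the enantioselective intramolecular carbene C–H insertion of alkyl diazoacetates catalysed by chiral dirhodium carboxamidates, which is established for 3-arylpropyl diazoacetates. The one ring closed is the five-membered lactone, closed as a 1,5-C–H insertion (carbene carbon counted as atom 1) through a five-membered cyclic transition state that contains the ester C–O bond. The only new stereocentre, C4, is controlled by the catalyst, whose chiral imidazolidinone carboxamidate ligands discriminate the two enantiotopic hydrogens of the prochiral CH2, the 4S antipode being chosen to deliver (S). The step needs site selectivity for this CH2 over the O–CH2 group (four-membered closure), the benzylic CH2 (six-membered closure) and cycloaddition to the electron-rich veratryl ring; the ester tether secures it by placing only the central CH2 within reach of a five-membered transition state and by deactivating the O–CH2 hydrogens, and the weakly electrophilic carboxamidate-bound carbene reinforces this preference. Slow addition keeps the diazo concentration low and should suppress carbene dimerisation.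

Step 4
Reactants: 8 3,4-dihydroxy-5-methoxybenzaldehyde
Product: 9 4-(benzyloxy)-3-hydroxy-5-methoxybenzaldehyde
Conditions: BnBr (1.05 equiv), Li2CO3 (1.5 equiv), DMF, 45 °C
Reagents that add atoms: benzyl bromide BrCc1ccccc1
Why: Williamson etherification that should be selective for the 4-OH, because the hydroxyl para to the formyl group is the more acidic and the weak base forms only that phenoxide.

Step 5
Reactants: 9 4-(benzyloxy)-3-hydroxy-5-methoxybenzaldehyde; 10 4-fluoro-3-methoxybenzaldehyde
Product: 11 4-(benzyloxy)-3-(4-formyl-2-methoxyphenoxy)-5-methoxybenzaldehyde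
Conditions: K2CO3, DMSO, 120 °C, under N2
Reagents that add atoms: none
Why: Nucleophilic aromatic substitution (SNAr, addition–elimination) of the phenoxide of 9 on the fluoroarene activated by its para-formyl group, with fluoride as leaving group; the benzyl ether and both non-enolisable aldehydes tolerate carbonate.

Step 6
Reactants: 11 4-(benzyloxy)-3-(4-formyl-2-methoxyphenoxy)-5-methoxybenzaldehyde
Product: 14 [4-(benzyloxy)-3-[4-(hydroxymethyl)-2-methoxyphenoxy]-5-methoxyphenyl]methanol, via ring A hydroxy aldehyde 12 (not isolated), via ring B hydroxy aldehyde 13 (not isolated)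
Conditions: NaBH4, MeOH/THF, 0 °C
Reagents that add atoms: none
Why: Borohydride reduction of both aryl aldehydes to the benzylic alcohols; the aryl ethers are inert to hydride.

Step 7
Reactants: 14 [4-(benzyloxy)-3-[4-(hydroxymethyl)-2-methoxyphenoxy]-5-methoxyphenyl]methanol
Product: 17 2-(benzyloxy)-5-(bromomethyl)-1-[4-(bromomethyl)-2-methoxyphenoxy]-3-methoxybenzene, via ring A bromo alcohol 15 (not isolated), via ring B bromo alcohol 16 (not isolated)
Conditions: PBr3 (0.8 equiv), CH2Cl2, 0 °C; used at once
Reagents that add atoms: phosphorus tribromide BrP(Br)Br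
Why: Conversion of benzylic alcohols into bromides through bromophosphite esters and SN2 displacement by bromide, under conditions that benzyl and methyl aryl ethers survive.

Step 8
Reactants: 7 (4S)-4-[(3,4-dimethoxyphenyl)methyl]oxolan-2-one (2.4 equiv); 17 2-(benzyloxy)-5-(bromomethyl)-1-[4-(bromomethyl)-2-methoxyphenoxy]-3-methoxybenzene
Product: 21 O-benzyl ether of the target with (3S,4S) configuration in both lactone rings, via lithium enolate 18 (not isolated), via ring A monoalkylated bromide 19 (not isolated), via ring B monoalkylated bromide 20 (not isolated)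
Conditions: LiN(iPr)2 (2.3 equiv), THF, −78 °C; then 17 (1.0 equiv), DMPU, −78 to −30 °C
Reagents that add atoms: none
Why: Alkylation of a lithium lactone enolate by a benzylic bromide (SN2) at both arms, in which the electrophile should approach each enolate anti to the C4 dimethoxybenzyl group, so that C3 is set trans (3S) by 1,2-induction from C4 as is general for 4-substituted butyrolactone enolates.

Step 9
Reactants: 21 O-benzyl ether of the target
Product: 22 (3S,4S)-3-[[3-[4-[[(3S,4S)-4-[(3,4-dimethoxyphenyl)methyl]-2-oxooxolan-3-yl]methyl]-2-methoxyphenoxy]-4-hydroxy-5-methoxyphenyl]methyl]-4-[(3,4-dimethoxyphenyl)methyl]oxolan-2-one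
Conditions: H2 (1 atm), 10% Pd/C, EtOAc/EtOH, rt
Reagents that add atoms: none
Why: Hydrogenolysis of the benzyl aryl ether on palladium under neutral conditions, which should leave the diaryl ether, the methyl ethers and both lactones untouched and should not epimerise C3.

**Compound list**

1 | 3-(3,4-dimethoxyphenyl)propan-1-ol | COc1ccc(CCCO)cc1OC | starting material
2 | bromoacetyl bromide | BrCC(Br)=O | starting material
3 | 3-(3,4-dimethoxyphenyl)propyl 2-bromoacetate | COc1ccc(CCCOC(=O)CBr)cc1OC | intermediate
4 | alkylated ditosylhydrazide: 3-(3,4-dimethoxyphenyl)propyl 2-[1,2-bis(4-methylphenylsulfonyl)hydrazinyl]acetate | COc1ccc(CCCOC(=O)CN(NS(=O)(=O)c2ccc(C)cc2)S(=O)(=O)c2ccc(C)cc2)cc1OC | intermediate (not isolated)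
5 | tosyldiazene: 3-(3,4-dimethoxyphenyl)propyl 2-[(E)-(4-methylphenylsulfonyl)diazenyl]acetate | COc1ccc(CCCOC(=O)C/N=N/S(=O)(=O)c2ccc(C)cc2)cc1OC | intermediate (not isolated)
6 | 3-(3,4-dimethoxyphenyl)propyl 2-diazoacetate | COc1ccc(CCCOC(=O)C=[N+]=[N-])cc1OC | intermediate
7 | (4S)-4-[(3,4-dimethoxyphenyl)methyl]oxolan-2-one | COc1ccc(C[C@@H]2COC(=O)C2)cc1OC | intermediate
8 | 3,4-dihydroxy-5-methoxybenzaldehyde | COc1cc(C=O)cc(O)c1O | starting material
9 | 4-(benzyloxy)-3-hydroxy-5-methoxybenzaldehyde | COc1cc(C=O)cc(O)c1OCc1ccccc1 | intermediate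
10 | 4-fluoro-3-methoxybenzaldehyde | COc1cc(C=O)ccc1F | starting material
11 | 4-(benzyloxy)-3-(4-formyl-2-methoxyphenoxy)-5-methoxybenzaldehyde (ring A = the 2-methoxyphenoxy ring, ring B = the ring carrying OBn) | COc1cc(C=O)ccc1Oc1cc(C=O)cc(OC)c1OCc1ccccc1 | intermediate
12 | ring A hydroxy aldehyde: 4-(benzyloxy)-3-[4-(hydroxymethyl)-2-methoxyphenoxy]-5-methoxybenzaldehyde | COc1cc(CO)ccc1Oc1cc(C=O)cc(OC)c1OCc1ccccc1 | intermediate (not isolated)
13 | ring B hydroxy aldehyde: 4-[2-(benzyloxy)-5-(hydroxymethyl)-3-methoxyphenoxy]-3-methoxybenzaldehyde | COc1cc(C=O)ccc1Oc1cc(CO)cc(OC)c1OCc1ccccc1 | intermediate (not isolated)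
14 | [4-(benzyloxy)-3-[4-(hydroxymethyl)-2-methoxyphenoxy]-5-methoxyphenyl]methanol | COc1cc(CO)ccc1Oc1cc(CO)cc(OC)c1OCc1ccccc1 | intermediate
15 | ring A bromo alcohol: [4-(benzyloxy)-3-[4-(bromomethyl)-2-methoxyphenoxy]-5-methoxyphenyl]methanol | COc1cc(CBr)ccc1Oc1cc(CO)cc(OC)c1OCc1ccccc1 | intermediate (not isolated)
16 | ring B bromo alcohol: [4-[2-(benzyloxy)-5-(bromomethyl)-3-methoxyphenoxy]-3-methoxyphenyl]methanol | COc1cc(CO)ccc1Oc1cc(CBr)cc(OC)c1OCc1ccccc1 | intermediate (not isolated)
17 | 2-(benzyloxy)-5-(bromomethyl)-1-[4-(bromomethyl)-2-methoxyphenoxy]-3-methoxybenzene | COc1cc(CBr)ccc1Oc1cc(CBr)cc(OC)c1OCc1ccccc1 | intermediate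
18 | lithium enolate of 7, (4S) | COc1ccc(C[C@@H]2COC(O[Li])=C2)cc1OC | intermediate (not isolated)
19 | ring A monoalkylated bromide: (3S,4S)-lactone on the ring A benzyl arm, CH2Br on ring B | COc1ccc(C[C@@H]2COC(=O)[C@H]2Cc2ccc(Oc3cc(CBr)cc(OC)c3OCc3ccccc3)c(OC)c2)cc1OC | intermediate (not isolated)
20 | ring B monoalkylated bromide: (3S,4S)-lactone on the ring B benzyl arm, CH2Br on ring A | COc1ccc(C[C@@H]2COC(=O)[C@H]2Cc2cc(OC)c(OCc3ccccc3)c(Oc3ccc(CBr)cc3OC)c2)cc1OC | intermediate (not isolated)
21 | O-benzyl ether of the target, (3S,4S) in both lactone rings | COc1ccc(C[C@@H]2COC(=O)[C@H]2Cc2ccc(Oc3cc(C[C@@H]4C(=O)OC[C@H]4Cc4ccc(OC)c(OC)c4)cc(OC)c3OCc3ccccc3)c(OC)c2)cc1OC | intermediate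
22 | CNP0183104.1, (3S,4S) in both lactone rings | COc1ccc(C[C@@H]2COC(=O)[C@H]2Cc2ccc(Oc3cc(C[C@@H]4C(=O)OC[C@H]4Cc4ccc(OC)c(OC)c4)cc(OC)c3O)c(OC)c2)cc1OC | target

**Step count and risks**

Total step count: 9. Longest linear sequence: 6 steps (steps 4, 5, 6, 7, 8, 9, from 8 to 22); the lactone branch (steps 1, 2, 3) joins at step 8.

Steps most likely to fail:

1. Step 3. The catalyst-bound carbene may be diverted into cycloaddition with the electron-rich arene, insertion at the benzylic or O–CH2 positions or dimerisation, or the enantiotopic hydrogens may be discriminated incompletely. The fallback keeps the same C3–C4 ring closure but performs it on an alkene and then releases ring strain. It sets out from bromoacetyl bromide 2, which acylates commercial (E)-3-(3,4-dimethoxyphenyl)prop-2-en-1-ol (NaHCO3, MeCN) to (E)-3-(3,4-dimethoxyphenyl)prop-2-en-1-yl 2-bromoacetate F1. TsNHNHTs and DBU in THF should convert this, through the alkylated ditosylhydrazide F2 and the tosyldiazene F3 (neither isolated), into (E)-3-(3,4-dimethoxyphenyl)prop-2-en-1-yl 2-diazoacetate F4. Intramolecular cyclopropanation with the Rh2(MPPIM)4 antipode that gives the required series should afford (1R,5S,6S)-6-(3,4-dimethoxyphenyl)-3-oxabicyclo[3.1.0]hexan-2-one F5, in which the carbene carbon is again bonded to the future C4. Hydrogenolysis (H2, Pd/C, EtOAc) of the strained C1–C6 cyclopropane bond, which is activated by both the aryl and the carbonyl group, should then open the cyclopropane to lactone 7, where the route is rejoined.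

2. Step 8. The labile bis(benzyl bromide) may decompose or self-condense before the second alkylation, or proton transfer between product and enolate may cause incomplete or over-alkylation. The fallback replaces alkylation by aldol addition and sets out from dialdehyde 11 and enolate 18 (generated from 7 as in step 8). Twofold aldol addition at −78 °C with AcOH quench at that temperature should give the bis-aldol adduct F6, trans across C3–C4 in both rings and a mixture of carbinol epimers. One hydrogenolysis (H2, Pd(OH)2/C, EtOAc/AcOH, no mineral acid, to avoid dehydration or Friedel–Crafts closure onto the veratryl ring) should cleave both benzylic C–OH bonds and the benzyl ether. This arrives directly at 22 and bypasses 14, 17 and 21.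

3. Step 5. Addition of the hindered phenoxide to the only moderately activated fluoroarene may be sluggish, with base-induced degradation of the aldehydes at the temperature required. The fallback is a copper-catalysed Ullmann-type coupling that sets out from phenol 9 and commercial 4-bromo-3-methoxybenzaldehyde (CuI, picolinic acid, K3PO4, DMSO, 90 °C) and comes back at dialdehyde 11 without any new compound.

**Further compounds**

F1 | step 3 | (E)-3-(3,4-dimethoxyphenyl)prop-2-en-1-yl 2-bromoacetate | COc1ccc(/C=C/COC(=O)CBr)cc1OC
F2 | step 3 | alkylated ditosylhydrazide: (E)-3-(3,4-dimethoxyphenyl)prop-2-en-1-yl 2-[1,2-bis(4-methylphenylsulfonyl)hydrazinyl]acetate | COc1ccc(/C=C/COC(=O)CN(NS(=O)(=O)c2ccc(C)cc2)S(=O)(=O)c2ccc(C)cc2)cc1OC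
F3 | step 3 | tosyldiazene: (E)-3-(3,4-dimethoxyphenyl)prop-2-en-1-yl 2-[(E)-(4-methylphenylsulfonyl)diazenyl]acetate | COc1ccc(/C=C/COC(=O)C/N=N/S(=O)(=O)c2ccc(C)cc2)cc1OC
F4 | step 3 | (E)-3-(3,4-dimethoxyphenyl)prop-2-en-1-yl 2-diazoacetate | COc1ccc(/C=C/COC(=O)C=[N+]=[N-])cc1OC
F5 | step 3 | (1R,5S,6S)-6-(3,4-dimethoxyphenyl)-3-oxabicyclo[3.1.0]hexan-2-one | COc1ccc([C@H]2[C@@H]3COC(=O)[C@H]23)cc1OC
F6 | step 8 | bis-aldol adduct, (3R,4S) by CIP in both lactone rings (same 3,4-trans arrangement as the target), carbinol centres as epimer mixture | COc1ccc(C[C@@H]2COC(=O)[C@H]2C(O)c2ccc(Oc3cc(C(O)[C@@H]4C(=O)OC[C@H]4Cc4ccc(OC)c(OC)c4)cc(OC)c3OCc3ccccc3)c(OC)c2)cc1OC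
F0 | step 5 | none | none
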